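**Strategy**

Atoms are numbered as in isochromene (ring A: O2, C1, C8a, C4a, C4, C3; ring B: C4a–C8a). Everything rests on cutting the enol-ether double bond C3=C4 of ring A. C3 is the carbonyl carbon of a dienoate ester on the C1 oxygen; C4 is the γ-carbon of the ring B enone (C6=O, C5=C4a) and can carry phosphorus as a vinylogous acyl-stabilised ylide. One intramolecular ester Wittig olefination closes ring A, brings in the complete side chain and finishes the conjugated chromophore. Its precursor is a monocyclic cyclohexenone with all three ring stereocentres, a C4 allylic chloride and the (2E,4E,6R)-dienoate on O2; C5 is chlorinated last.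

Key step: step 13

Remark (assumption): (R)-2-methylbutan-1-ol (1) and (2E)-4-chlorobut-2-enoic acid (10) are taken as purchasable in the stated form; the isochromene locants of the target are used for the corresponding atoms of all intermediates.

**Route**

Step 1
Reactants: 1 (R)-2-methylbutan-1-ol; 2 2-(triphenylphosphoranylidene)propanal
Product: 4 (2E,4R)-2,4-dimethylhex-2-enal, via (R)-2-methylbutanal 3 (not isolated)
Conditions: TEMPO (cat.), PhI(OAc)2, CH2Cl2, rt; then 2, toluene, 80 °C (sealed)
Reagents that add atoms: none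
Why: TEMPO/PhI(OAc)2 oxidation gives the volatile, epimerisable aldehyde, which is trapped in the same flask by the stabilised formyl ylide in an E-selective Wittig reaction; the stereocentre comes from 1 and is not touched.

Step 2
Reactants: 4 (2E,4R)-2,4-dimethylhex-2-enal; 5 triethyl phosphonoacetate
Product: 6 ethyl (2E,4E,6R)-4,6-dimethylocta-2,4-dienoate
Conditions: NaH, THF, 0 °C; then 4, 0 °C to rt
Reagents that add atoms: none
Why: Horner–Wadsworth–Emmons olefination with a preformed stabilised phosphonate anion should give the new disubstituted double bond E.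

Step 3
Reactants: 6 ethyl (2E,4E,6R)-4,6-dimethylocta-2,4-dienoate
Product: 7 (2E,4E,6R)-4,6-dimethylocta-2,4-dienoic acid
Conditions: LiOH, THF/MeOH/H2O, rt; then 1 M HCl
Reagents that add atoms: lithium hydroxide, [Li+].[OH-]
Why: Ester saponification; the remote C6 stereocentre is not enolisable under these conditions.

Step 4
Reactants: 8 3-methylbut-3-en-2-one
Product: 9 tert-butyl(dimethyl)[(3-methylbuta-1,3-dien-2-yl)oxy]silane
Conditions: TBSOTf, Et3N, CH2Cl2, 0 °C
Reagents that add atoms: tert-butyldimethylsilyl triflate, CC(C)(C)[Si](C)(C)OS(=O)(=O)C(F)(F)F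
Why: Soft enolisation and O-silylation of the methyl ketone gives the 2-silyloxy diene (silyl enol ether formation).

Step 5
Reactants: 10 (2E)-4-chlorobut-2-enoic acid; 11 (4R)-4-benzyl-1,3-oxazolidin-2-one
Product: 13 (4R)-4-benzyl-3-[(2E)-4-chlorobut-2-enoyl]-1,3-oxazolidin-2-one, via (2E)-4-chlorobut-2-enoyl chloride 12 (not isolated)
Conditions: (COCl)2, DMF (cat.), CH2Cl2, 0 °C to rt, evaporate; then 11, n-BuLi, THF, −78 °C
Reagents that add atoms: none
Why: N-acylation of the lithiated oxazolidinone auxiliary by the acid chloride made in situ, at a temperature where the allylic chloride is inert.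

Step 6
Reactants: 9 tert-butyl(dimethyl)[(3-methylbuta-1,3-dien-2-yl)oxy]silane; 13 (4R)-4-benzyl-3-[(2E)-4-chlorobut-2-enoyl]-1,3-oxazolidin-2-one
Product: 14 (4R)-4-benzyl-3-{[(1R,6R)-4-{[tert-butyl(dimethyl)silyl]oxy}-6-(chloromethyl)-3-methylcyclohex-3-en-1-yl]carbonyl}-1,3-oxazolidin-2-one
Conditions: Et2AlCl (1.4 equiv), CH2Cl2, −78 to −30 °C; aq. NaHCO3 quench
Reagents that add atoms: none
Why: Auxiliary-controlled Diels–Alder reaction: in the Et2AlCl chelate the s-cis enoyl unit is shielded on one face by the benzyl group, so the diene adds to the open face with its siloxy-activated terminus (C5) bonding to the β-carbon (C4a), which sets C8a as R and, through the E dienophile, C4a trans to it.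

Step 7
Reactants: 14 (Diels–Alder adduct)
Product: 15 [(1R,6R)-4-{[tert-butyl(dimethyl)silyl]oxy}-6-(chloromethyl)-3-methylcyclohex-3-en-1-yl]methanol
Conditions: LiBH4, MeOH (1 equiv), THF, 0 °C
Reagents that add atoms: none
Why: Reductive cleavage of the N-acyl oxazolidinone gives the C1 primary alcohol and returns the auxiliary, while the silyl enol ether masks the C6 ketone and the alkyl chloride is inert to LiBH4.

Step 8
Reactants: 15 (silyl enol ether alcohol)
Product: 16 (4R,5R)-5-(chloromethyl)-4-(hydroxymethyl)-2-methylcyclohex-2-en-1-one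
Conditions: Pd(OAc)2 (1.1 equiv), MeCN, rt
Reagents that add atoms: none
Why: Saegusa–Ito oxidation: the palladium enolate at C7 should undergo β-hydride elimination towards ring carbon C8 to give the endocyclic C7=C8 enone.

Step 9
Reactants: 16 (enone)
Product: 17 (2R,3R,4R,5R)-5-(chloromethyl)-2,3-dihydroxy-4-(hydroxymethyl)-2-methylcyclohexan-1-one
Conditions: OsO4 (5 mol%), NMO, citric acid, t-BuOH/H2O, rt
Reagents that add atoms: osmium tetroxide, O=[Os](=O)(=O)=O, re-oxidised by N-methylmorpholine N-oxide, C[N+]1([O-])CCOCC1, the net source of both oxygens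
Why: Catalytic syn-dihydroxylation (citric acid for the electron-poor alkene) should occur on the face anti to the allylic C8a hydroxymethyl group, setting C7 and C8 with both oxygens cis to each other and trans to C1.

Step 10
Reactants: 17 (triol); 7 (2E,4E,6R)-4,6-dimethylocta-2,4-dienoic acid
Product: 18 [(1R,2R,3R,6R)-6-(chloromethyl)-2,3-dihydroxy-3-methyl-4-oxocyclohexyl]methyl (2E,4E,6R)-4,6-dimethylocta-2,4-dienoate
Conditions: 7 (1.05 equiv), DCC, DMAP (cat.), CH2Cl2, −20 to 0 °C
Reagents that add atoms: none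
Why: Steglich esterification should be selective for the unhindered primary C1 alcohol over the flanked secondary C8 and tertiary C7 hydroxyls.

Step 11
Reactants: 18 (diol ester)
Product: 19 [(1R,2R,3R,6R)-2-acetoxy-6-(chloromethyl)-3-hydroxy-3-methyl-4-oxocyclohexyl]methyl (2E,4E,6R)-4,6-dimethylocta-2,4-dienoate
Conditions: Ac2O, pyridine, DMAP (cat.), CH2Cl2, rt
Reagents that add atoms: acetic anhydride, CC(=O)OC(C)=O
Why: DMAP-catalysed acetylation of the equatorial secondary C8 alcohol; the tertiary C7 alcohol should not react at room temperature, and acetylation also removes the retro-aldol-prone β-hydroxy ketone.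

Step 12
Reactants: 19 (acetate)
Product: 22 [(1R,5R,6R)-6-acetoxy-2-(chloromethyl)-5-hydroxy-5-methyl-4-oxocyclohex-2-en-1-yl]methyl (2E,4E,6R)-4,6-dimethylocta-2,4-dienoate, via the bis-silyl enol ether 20 (not isolated), via the silyl ether enone 21 (not isolated)
Conditions: TMSOTf, Et3N, CH2Cl2, 0 °C; then IBX·MPO (2-iodoxybenzoic acid–4-methoxypyridine N-oxide complex), DMSO, rt; then 1 M HCl, THF
Reagents that add atoms: none
Why: Soft enolisation can only go towards C5 (C7 is quaternary), and the silyl enol ether is dehydrogenated to the C5=C4a enone by the IBX·MPO complex, a metal-free counterpart of the Saegusa–Ito oxidation chosen because zerovalent palladium would insert into the allylic chloride that forms; dilute acid then cleaves the tertiary silyl ether.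

Step 13
Reactants: 22 (γ-chloro enone ester)
Product: 25 (7R,8R,8aR)-3-[(1E,3E,5R)-3,5-dimethylhepta-1,3-dien-1-yl]-7-hydroxy-7-methyl-6-oxo-6,7,8,8a-tetrahydro-1H-isochromen-8-yl acetate, via tributylphosphonium chloride 23 (not isolated), via phosphorus ylide 24 (not isolated)
Conditions: PBu3, MeCN, rt; then Et3N, 80 °C (dilute)
Reagents that add atoms: none
Why: SN2 displacement of the allylic chloride by PBu3 gives phosphonium salt 23, whose P–CH2 protons (α to phosphorus, γ to the enone) are removed by Et3N to give the vinylogous acyl-stabilised ylide 24; its C4 adds to the dienoate carbonyl C3 and the oxaphosphetane collapses to Bu3P=O and the C3=C4 enol ether. The closest known reaction type is the intramolecular Wittig olefination of ester carbonyls by acyloxy-tethered stabilised ylides, used for benzofurans, chromenes and penem-type enol (thio)ethers. Ring A closes in a 6-exo-trig mode (C4 onto the exocyclic C3=O), giving the fused 1H-isochromene skeleton. No stereocentre is created: C3 and C4 become sp2 in an endocyclic double bond, and C7, C8 and C8a are spectators because only a mild amine base is present and the γ-hydrogen at C8a should stay in place. The step needs C4 rather than C5 to attack and the C1 dienoate rather than the C8 acetate or C6 ketone to be attacked: phosphorus fixes the nucleophilic carbon, closure onto the acetate would put the C4a=C5 double bond at a bridgehead, and only the dienoate carbonyl is reachable through an unstrained six-membered transition state. The trialkylphosphine ylide is chosen for its higher nucleophilicity, and the closure is driven by the P=O bond and the extended O2–C3=C4–C4a=C5–C6=O chromophore.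

Step 14
Reactants: 25 (deschloro bicycle)
Product: 26 (7R,8R,8aR)-5-chloro-3-[(1E,3E,5R)-3,5-dimethylhepta-1,3-dien-1-yl]-7-hydroxy-7-methyl-6-oxo-6,7,8,8a-tetrahydro-1H-isochromen-8-yl acetate (target)
Conditions: NCS (1.05 equiv), MeCN, 0 °C to rt
Reagents that add atoms: N-chlorosuccinimide, O=C1CCC(=O)N1Cl
Why: Electrophilic chlorination of the δ-alkoxy dienone should take place at C5, the terminus of the O2–C3=C4–C4a=C5 dienol ether that is also α to the carbonyl and is the position halogenated in azaphilone-type chromophores.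

**Compound list**

1 | (R)-2-methylbutan-1-ol | CC[C@@H](C)CO | starting material
2 | 2-(triphenylphosphoranylidene)propanal | CC(C=O)=P(c1ccccc1)(c1ccccc1)c1ccccc1 | starting material
3 | (R)-2-methylbutanal | CC[C@@H](C)C=O | intermediate
4 | (2E,4R)-2,4-dimethylhex-2-enal | CC[C@@H](C)/C=C(C)/C=O | intermediate
5 | triethyl phosphonoacetate | CCOC(=O)CP(=O)(OCC)OCC | starting material
6 | ethyl (2E,4E,6R)-4,6-dimethylocta-2,4-dienoate | CC[C@@H](C)/C=C(C)/C=C/C(=O)OCC | intermediate
7 | (2E,4E,6R)-4,6-dimethylocta-2,4-dienoic acid | CC[C@@H](C)/C=C(C)/C=C/C(=O)O | intermediate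
8 | 3-methylbut-3-en-2-one | CC(=O)C(C)=C | starting material
9 | tert-butyl(dimethyl)[(3-methylbuta-1,3-dien-2-yl)oxy]silane | C=C(C)C(=C)O[Si](C)(C)C(C)(C)C | intermediate
10 | (2E)-4-chlorobut-2-enoic acid | OC(=O)/C=C/CCl | starting material
11 | (4R)-4-benzyl-1,3-oxazolidin-2-one | O=C1N[C@H](Cc2ccccc2)CO1 | starting material
12 | (2E)-4-chlorobut-2-enoyl chloride | ClC(=O)/C=C/CCl | intermediate
13 | (4R)-4-benzyl-3-[(2E)-4-chlorobut-2-enoyl]-1,3-oxazolidin-2-one | O=C1OC[C@@H](Cc2ccccc2)N1C(=O)/C=C/CCl | intermediate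
14 | (4R)-4-benzyl-3-{[(1R,6R)-4-{[tert-butyl(dimethyl)silyl]oxy}-6-(chloromethyl)-3-methylcyclohex-3-en-1-yl]carbonyl}-1,3-oxazolidin-2-one | O=C1OC[C@@H](Cc2ccccc2)N1C(=O)[C@@H]3CC(C)=C(O[Si](C)(C)C(C)(C)C)C[C@H]3CCl | intermediate
15 | [(1R,6R)-4-{[tert-butyl(dimethyl)silyl]oxy}-6-(chloromethyl)-3-methylcyclohex-3-en-1-yl]methanol | OC[C@@H]1CC(C)=C(O[Si](C)(C)C(C)(C)C)C[C@H]1CCl | intermediate
16 | (4R,5R)-5-(chloromethyl)-4-(hydroxymethyl)-2-methylcyclohex-2-en-1-one | OC[C@@H]1C=C(C)C(=O)C[C@H]1CCl | intermediate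
17 | (2R,3R,4R,5R)-5-(chloromethyl)-2,3-dihydroxy-4-(hydroxymethyl)-2-methylcyclohexan-1-one | OC[C@@H]1[C@@H](O)[C@@](C)(O)C(=O)C[C@H]1CCl | intermediate
18 | [(1R,2R,3R,6R)-6-(chloromethyl)-2,3-dihydroxy-3-methyl-4-oxocyclohexyl]methyl (2E,4E,6R)-4,6-dimethylocta-2,4-dienoate | CC[C@@H](C)/C=C(C)/C=C/C(=O)OC[C@@H]1[C@@H](O)[C@@](C)(O)C(=O)C[C@H]1CCl | intermediate
19 | [(1R,2R,3R,6R)-2-acetoxy-6-(chloromethyl)-3-hydroxy-3-methyl-4-oxocyclohexyl]methyl (2E,4E,6R)-4,6-dimethylocta-2,4-dienoate | CC[C@@H](C)/C=C(C)/C=C/C(=O)OC[C@@H]1[C@@H](OC(C)=O)[C@@](C)(O)C(=O)C[C@H]1CCl | intermediate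
20 | bis(trimethylsilyl) derivative of 19 (C6 enol ether towards C5 and C7 silyl ether; configuration as in 19) | CC[C@@H](C)/C=C(C)/C=C/C(=O)OC[C@@H]1[C@@H](OC(C)=O)[C@@](C)(O[Si](C)(C)C)C(O[Si](C)(C)C)=C[C@H]1CCl | intermediate
21 | 7-O-trimethylsilyl ether of 22 (C5=C4a enone; configuration as in 22) | CC[C@@H](C)/C=C(C)/C=C/C(=O)OC[C@@H]1[C@@H](OC(C)=O)[C@@](C)(O[Si](C)(C)C)C(=O)C=C1CCl | intermediate
22 | [(1R,5R,6R)-6-acetoxy-2-(chloromethyl)-5-hydroxy-5-methyl-4-oxocyclohex-2-en-1-yl]methyl (2E,4E,6R)-4,6-dimethylocta-2,4-dienoate | CC[C@@H](C)/C=C(C)/C=C/C(=O)OC[C@@H]1[C@@H](OC(C)=O)[C@@](C)(O)C(=O)C=C1CCl | intermediate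
23 | tributylphosphonium chloride of 22 (PBu3 in place of the C4 chlorine; configuration as in 22) | CC[C@@H](C)/C=C(C)/C=C/C(=O)OC[C@@H]1[C@@H](OC(C)=O)[C@@](C)(O)C(=O)C=C1C[P+](CCCC)(CCCC)CCCC.[Cl-] | intermediate
24 | ylide of 23 (C4=PBu3, conjugated with the C5=C4a–C6=O enone; configuration as in 22) | CC[C@@H](C)/C=C(C)/C=C/C(=O)OC[C@@H]1[C@@H](OC(C)=O)[C@@](C)(O)C(=O)C=C1C=P(CCCC)(CCCC)CCCC | intermediate
25 | (7R,8R,8aR)-3-[(1E,3E,5R)-3,5-dimethylhepta-1,3-dien-1-yl]-7-hydroxy-7-methyl-6-oxo-6,7,8,8a-tetrahydro-1H-isochromen-8-yl acetate | CC[C@@H](C)/C=C(C)/C=C/C1=CC2=CC(=O)[C@](C)(O)[C@H](OC(C)=O)[C@H]2CO1 | intermediate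
26 | (7R,8R,8aR)-5-chloro-3-[(1E,3E,5R)-3,5-dimethylhepta-1,3-dien-1-yl]-7-hydroxy-7-methyl-6-oxo-6,7,8,8a-tetrahydro-1H-isochromen-8-yl acetate | CC[C@@H](C)/C=C(C)/C=C/C1=CC2=C(Cl)C(=O)[C@](C)(O)[C@H](OC(C)=O)[C@H]2CO1 | target

**Step count and risks**

Total steps: 14. Longest linear sequence: 10 steps (step 5, then steps 6 to 14); the acid branch (steps 1 to 3) joins at step 10 and the diene (step 4) at step 6.

Steps most likely to fail:

1. Step 13 (key step). The ylide may be too stabilised to add to the conjugated ester carbonyl, or acyl transfer may occur without olefination. Fallback: the same C3–C4 bond is closed from chloride 22 by a vinylogous Reformatsky-type acyl addition. Activated zinc dust in THF at rt should convert the allylic chloride into the zinc dienolate F1, whose γ-carbon C4 adds to the dienoate carbonyl to give the cyclic hemiketal F2 (mixture at C3). PPTS in warm toluene should then dehydrate it to the conjugated enol ether, and the route is rejoined at 25.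

2. Step 9. Facial selectivity of the osmylation may be poor, or the electron-poor enone may react so slowly that the free γ-chloro alcohol cyclises. Fallback: starting from enone 16, the primary alcohol is first converted into the tert-butyldiphenylsilyl ether F3 (TBDPSCl, imidazole, DMF), so that the C8a substituent becomes a much larger shield. Dihydroxylation under the same OsO4/NMO conditions should give the silyl ether diol F4. HF·pyridine in THF then frees the primary alcohol, and the route is rejoined at triol 17.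

3. Step 12. The dehydrogenation may stall, or the N-oxide may attack the newly formed allylic chloride and over-oxidise it. Fallback: starting from acetate 19, the bis-silyl enol ether 20 is made as before and treated with PhSeCl (CH2Cl2, −78 °C) to give the α-phenylselanyl ketone F5, selenium entering anti to the C4a chloromethyl group. Oxidation with H2O2/pyridine at 0 °C gives the selenoxide F6, which should undergo syn-elimination with the cis hydrogen at C4a. This rejoins the route at silyl ether enone 21, which the acidic work-up of step 12 converts into 22.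

Further compounds
F1 | step 13 | chlorozinc dienolate of 22 (O6–ZnCl, exocyclic C4 methylene, C5=C6) | CC[C@@H](C)/C=C(C)/C=C/C(=O)OC[C@@H]1[C@@H](OC(C)=O)[C@@](C)(O)C(O[Zn]Cl)=CC1=C
F2 | step 13 | (7R,8R,8aR)-3-[(1E,3E,5R)-3,5-dimethylhepta-1,3-dien-1-yl]-3,7-dihydroxy-7-methyl-6-oxo-3,4,6,7,8,8a-hexahydro-1H-isochromen-8-yl acetate (cyclic hemiketal, mixture at C3) | CC[C@@H](C)/C=C(C)/C=C/C1(O)CC2=CC(=O)[C@](C)(O)[C@H](OC(C)=O)[C@H]2CO1
F3 | step 9 | (4R,5R)-4-{[tert-butyl(diphenyl)silyl]oxymethyl}-5-(chloromethyl)-2-methylcyclohex-2-en-1-one | CC(C)(C)[Si](OC[C@@H]1C=C(C)C(=O)C[C@H]1CCl)(c1ccccc1)c1ccccc1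
F4 | step 9 | (2R,3R,4R,5R)-4-{[tert-butyl(diphenyl)silyl]oxymethyl}-5-(chloromethyl)-2,3-dihydroxy-2-methylcyclohexan-1-one | CC(C)(C)[Si](OC[C@@H]1[C@@H](O)[C@@](C)(O)C(=O)C[C@H]1CCl)(c1ccccc1)c1ccccc1
F5 | step 12 | 5-phenylselanyl ketone from 20 (7-O-trimethylsilyl ether of 19 carrying SePh at C5, trans to the C4a chloromethyl group) | CC[C@@H](C)/C=C(C)/C=C/C(=O)OC[C@@H]1[C@@H](OC(C)=O)[C@@](C)(O[Si](C)(C)C)C(=O)[C@H]([Se]c2ccccc2)[C@H]1CCl
F6 | step 12 | selenoxide of F5 | CC[C@@H](C)/C=C(C)/C=C/C(=O)OC[C@@H]1[C@@H](OC(C)=O)[C@@](C)(O[Si](C)(C)C)C(=O)[C@H]([Se](=O)c2ccccc2)[C@H]1CCl
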